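**Retrosynthetic overview**

1. The target (achiral) is taken back to its bis(triisopropylsilyl) ether; the last step is a global desilylation.
2. The pyran ring is opened at the O1–C2 bond to a vinyl o-quinone methide, which comes from an o-(1-methoxy-3-methylbut-2-enyl)phenol by loss of methanol. That phenol is the direct product of a cyclobutenone + siloxyalkyne benzannulation, so ring A and the pyran ring are both made in one thermal operation from a monocyclic and an acyclic fragment.
3. Enabling feature: the pyran array O1–C2(CH3)2–C3=C4–C4a=C8a is the closed valence isomer of a 1-oxatriene (an o-quinone methide of ring A). Ring A carries its two oxygens (on C8a and C5) meta to each other with C4a between them, which is exactly the pattern that a vinylketene C=O plus an ynol ether C–O writes.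
4. Cyclobutenone fragment: ketene from 5-methylhex-4-enoic acid + ethoxyacetylene ([2+2]), then the Grignard reagent from 4-(2-bromoethyl)phenol. Alkyne fragment: 3-methylbut-2-enal + ethynylmagnesium bromide, O-methylation, acetylide oxidation/O-silylation.
5. Order of ring formation: the 4-hydroxyphenyl ring is bought; the cyclobutenone (temporary ring) is made in step 2; ring A (benzene) and then the pyran ring are both closed in step 8.

Key step: step 8

Assumption: the target has no stereocentre and no stereogenic double bond, so no stereocontrol is needed; the stereocentres of intermediates 5, 9, 10, 13–17 and 19–22 are racemic or mixed and are all erased in step 8; compounds 1, 3, 6, 11 and 12 are taken as purchasable.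

**Step 1**
Reactants: 1 5-methylhex-4-enoic acid
Product: 2 5-methylhex-4-enoyl chloride
Conditions: (COCl)2, DMF (cat.), CH2Cl2, 0 °C to rt
Reagents that add atoms: oxalyl chloride, O=C(Cl)C(=O)Cl
Why: Acyl chloride formation through the catalytic chloroiminium (Vilsmeier-type) species needs no strong acid or heat, so the trisubstituted alkene should be untouched.

**Step 2**
Reactants: 2 5-methylhex-4-enoyl chloride; 3 ethoxyacetylene
Product: 5 3-ethoxy-4-(3-methylbut-2-en-1-yl)cyclobut-2-en-1-one (racemic), via (3-methylbut-2-en-1-yl)ketene 4 (not isolated)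
Conditions: 3 (2 equiv), Et3N, Et2O, rt, slow addition of 2
Reagents that add atoms: none
Why: Dehydrochlorination with Et3N gives aldoketene 4, which is trapped in a ketene–ynol ether [2+2] cycloaddition (ketene carbonyl carbon to the unsubstituted, nucleophilic alkyne carbon), slow addition into excess 3 keeping ketene dimerisation down; the ring stereocentre forms racemic and is erased in step 8.

**Step 3**
Reactants: 6 4-(2-bromoethyl)phenol
Product: 7 [4-(2-bromoethyl)phenoxy]triisopropylsilane
Conditions: TIPSCl, imidazole, CH2Cl2, 0 °C to rt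
Reagents that add atoms: chlorotriisopropylsilane (TIPSCl), CC(C)[Si](Cl)(C(C)C)C(C)C
Why: Imidazole-mediated silylation of the phenol is faster than any displacement of the primary bromide, and the triisopropylsilyl ether is chosen because it should survive the Grignard reagent, dilute acid and 120 °C.

**Step 4**
Reactants: 7 [4-(2-bromoethyl)phenoxy]triisopropylsilane; 5 3-ethoxy-4-(3-methylbut-2-en-1-yl)cyclobut-2-en-1-one
Product: 10 4-(3-methylbut-2-en-1-yl)-3-{2-[4-(triisopropylsilyloxy)phenyl]ethyl}cyclobut-2-en-1-one (racemic), via Grignard reagent 8 (not isolated), via cyclobutenol adduct 9 (not isolated)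
Conditions: Mg, THF, rt; then 5, −78 °C; then 1 M HCl, 0 °C to rt
Reagents that add atoms: water, O
Why: Grignard addition to the vinylogous ester followed by acid hydrolysis of the enol ether and dehydration (the 1,3-carbonyl transposition used to make 3-substituted cyclobutenones from 3-ethoxycyclobutenones) puts the arylethyl group on C3, and since the prenyl-bearing carbon is bonded to both C1 and C3 the 1,2- and 1,4-modes of addition converge on the same constitution; the C4 stereocentre stays racemic.

**Step 5**
Reactants: 11 3-methylbut-2-enal; 12 ethynylmagnesium bromide (HC≡CMgBr)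
Product: 13 5-methylhex-4-en-1-yn-3-ol (racemic)
Conditions: THF, −78 to 0 °C; aq NH4Cl
Reagents that add atoms: none
Why: 1,2-addition of an alkynyl Grignard reagent to the enal carbonyl; the carbinol stereocentre forms racemic and is erased in step 8.

**Step 6**
Reactants: 13 5-methylhex-4-en-1-yn-3-ol
Product: 14 3-methoxy-5-methylhex-4-en-1-yne (racemic)
Conditions: NaH, MeI, THF, 0 °C to rt
Reagents that add atoms: iodomethane, CI
Why: Williamson ether synthesis, the alkoxide forming much faster than the acetylide with NaH so that methylation should occur on oxygen only.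

**Step 7**
Reactants: 14 3-methoxy-5-methylhex-4-en-1-yne
Product: 17 [(3-methoxy-5-methylhex-4-en-1-yn-1-yl)oxy]triisopropylsilane (racemic), via lithium acetylide 15 (not isolated), via lithium ynolate 16 (not isolated)
Conditions: n-BuLi, THF, −78 °C; t-BuOOLi (from t-BuOOH + LiN(SiMe3)2), −78 to 0 °C; TIPSOTf, −78 to 0 °C
Reagents that add atoms: tert-butyl hydroperoxide, CC(C)(C)OO; triisopropylsilyl trifluoromethanesulfonate, CC(C)[Si](OS(=O)(=O)C(F)(F)F)(C(C)C)C(C)C
Why: The lithium acetylide is oxidised by electrophilic oxygen transfer from lithium tert-butyl peroxide to the ynolate, which the bulky silyl triflate traps on oxygen (the established acetylide oxidation/O-silylation route to siloxyalkynes).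

**Step 8**
Reactants: 10 4-(3-methylbut-2-en-1-yl)-3-{2-[4-(triisopropylsilyloxy)phenyl]ethyl}cyclobut-2-en-1-one; 17 [(3-methoxy-5-methylhex-4-en-1-yn-1-yl)oxy]triisopropylsilane
Product: 24 2,2-dimethyl-8-(3-methylbut-2-en-1-yl)-5-(triisopropylsilyloxy)-7-{2-[4-(triisopropylsilyloxy)phenyl]ethyl}-2H-chromene, via vinylketene 18 (not isolated), via vinylcyclobutenone 19 (not isolated), via dienylketene 20 (not isolated), via cyclohexadienone 21 (not isolated), via phenol 22 (not isolated), via o-quinone methide 23 (not isolated)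
Conditions: 17 (1.3 equiv), 4 Å MS, PhMe, 80 °C then 120 °C, sealed tube
Reagents that add atoms: none
Why: Proposed new method: the closest known reaction type is the Danheiser benzannulation of cyclobutenones with siloxyalkynes, which the first stage follows exactly: strain-releasing 4π opening of 10 to vinylketene 18, [2+2] cycloaddition with 17 to 19 (the nucleophilic alkyne carbon, the one bearing the methoxyallyl arm, bonds to the ketene carbonyl carbon), 4π opening to dienylketene 20, 6π electrocyclisation to 21 and tautomerisation to phenol 22. What is new is that 22 is not the end: at 120 °C its free hydroxyl should expel methanol from the ortho carbon, which is benzylic, allylic and flanked by two oxygen-bearing ring carbons, through a six-membered hydrogen-bonded transition state, and the resulting vinyl o-quinone methide 23 is a 1-oxatriene that closes at once by oxa-6π electrocyclisation, forming the O–C(CH3)2 bond; a benzannulation/o-quinone methide/electrocyclisation cascade is known from chromium carbene complexes (CO)5Cr=C(OMe)(alkenyl) and alkenyl propargyl ethers, but not from cyclobutenones. Ring A is closed by thermal disrotatory 6π electrocyclisation of a dienylketene (C–C bond, six-membered) and the pyran ring by thermal disrotatory oxa-6π electrocyclisation of the dienone (O–C bond, six-membered). No stereocentre is created, and the racemic centres of 10 and 17 are erased. The step needs regiocontrol and a single oxygen for ring closure: the ynol ether polarisation places the five-carbon arm between the two oxygens, the only free hydroxyl is the one born from the ketene carbonyl next to the prenyl-bearing carbon while the other oxygen is held as its silyl ether, and allylic strain against that silyloxy group should keep the vinyl group of 23 syn to the carbonyl. The two temperature stages and the molecular sieves keep the released methanol away from the ketenes.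

**Step 9**
Reactants: 24 2,2-dimethyl-8-(3-methylbut-2-en-1-yl)-5-(triisopropylsilyloxy)-7-{2-[4-(triisopropylsilyloxy)phenyl]ethyl}-2H-chromene
Product: 25 7-[2-(4-hydroxyphenyl)ethyl]-2,2-dimethyl-8-(3-methylbut-2-en-1-yl)-2H-chromen-5-ol
Conditions: TBAF, AcOH, THF, 0 °C to rt
Reagents that add atoms: none
Why: Fluoride cleaves both aryl silyl ethers (desilylation), and the acetic acid buffer keeps the electron-rich chromenol from standing as an air-sensitive phenoxide.

**Compound list**

1 | 5-methylhex-4-enoic acid | CC(C)=CCCC(=O)O | starting material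
2 | 5-methylhex-4-enoyl chloride | CC(C)=CCCC(=O)Cl | intermediate
3 | ethoxyacetylene | C#COCC | starting material
4 | (3-methylbut-2-en-1-yl)ketene (5-methylhexa-1,4-dien-1-one) | CC(C)=CCC=C=O | intermediate
5 | 3-ethoxy-4-(3-methylbut-2-en-1-yl)cyclobut-2-en-1-one (racemic) | CCOC1=CC(=O)C1CC=C(C)C | intermediate
6 | 4-(2-bromoethyl)phenol | Oc1ccc(CCBr)cc1 | starting material
7 | [4-(2-bromoethyl)phenoxy]triisopropylsilane | CC(C)[Si](Oc1ccc(CCBr)cc1)(C(C)C)C(C)C | intermediate
8 | {2-[4-(triisopropylsilyloxy)phenyl]ethyl}magnesium bromide | Br[Mg]CCc1ccc(O[Si](C(C)C)(C(C)C)C(C)C)cc1 | intermediate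
9 | 3-ethoxy-4-(3-methylbut-2-en-1-yl)-1-{2-[4-(triisopropylsilyloxy)phenyl]ethyl}cyclobut-2-en-1-ol (mixture of racemic diastereomers) | CCOC1=CC(O)(CCc2ccc(O[Si](C(C)C)(C(C)C)C(C)C)cc2)C1CC=C(C)C | intermediate
10 | 4-(3-methylbut-2-en-1-yl)-3-{2-[4-(triisopropylsilyloxy)phenyl]ethyl}cyclobut-2-en-1-one (racemic) | O=C1C=C(CCc2ccc(O[Si](C(C)C)(C(C)C)C(C)C)cc2)C1CC=C(C)C | intermediate
11 | 3-methylbut-2-enal | CC(C)=CC=O | starting material
12 | ethynylmagnesium bromide | C#C[Mg]Br | starting material
13 | 5-methylhex-4-en-1-yn-3-ol (racemic) | CC(C)=CC(O)C#C | intermediate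
14 | 3-methoxy-5-methylhex-4-en-1-yne (racemic) | CC(C)=CC(OC)C#C | intermediate
15 | (3-methoxy-5-methylhex-4-en-1-yn-1-yl)lithium | CC(C)=CC(OC)C#C[Li] | intermediate
16 | lithium 3-methoxy-5-methylhex-4-en-1-yn-1-olate | CC(C)=CC(OC)C#CO[Li] | intermediate
17 | [(3-methoxy-5-methylhex-4-en-1-yn-1-yl)oxy]triisopropylsilane (racemic) | CC(C)=CC(OC)C#CO[Si](C(C)C)(C(C)C)C(C)C | intermediate
18 | (3E)-7-methyl-3-{2-[4-(triisopropylsilyloxy)phenyl]ethyl}octa-1,3,6-trien-1-one (vinylketene) | O=C=C/C(CCc1ccc(O[Si](C(C)C)(C(C)C)C(C)C)cc1)=C/CC=C(C)C | intermediate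
19 | 2-(1-methoxy-3-methylbut-2-en-1-yl)-4-{(3E)-7-methyl-1-[4-(triisopropylsilyloxy)phenyl]octa-3,6-dien-3-yl}-3-(triisopropylsilyloxy)cyclobut-2-en-1-one (mixture of diastereomers) | O=C1C(C(OC)C=C(C)C)=C(O[Si](C(C)C)(C(C)C)C(C)C)C1/C(CCc1ccc(O[Si](C(C)C)(C(C)C)C(C)C)cc1)=C/CC=C(C)C | intermediate
20 | dienylketene: 2-(1-methoxy-3-methylbut-2-en-1-yl)-9-methyl-3-(triisopropylsilyloxy)-5-{2-[4-(triisopropylsilyloxy)phenyl]ethyl}deca-1,3,5,8-tetraen-1-one, ketene-bearing carbon and C5 cis across C3=C4, C4 and C7 trans across C5=C6 | O=C=C(C(OC)C=C(C)C)/C(O[Si](C(C)C)(C(C)C)C(C)C)=C\C(CCc1ccc(O[Si](C(C)C)(C(C)C)C(C)C)cc1)=C\CC=C(C)C | intermediate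
21 | 2-(1-methoxy-3-methylbut-2-en-1-yl)-6-(3-methylbut-2-en-1-yl)-3-(triisopropylsilyloxy)-5-{2-[4-(triisopropylsilyloxy)phenyl]ethyl}cyclohexa-2,4-dien-1-one (mixture of diastereomers) | O=C1C(C(OC)C=C(C)C)=C(O[Si](C(C)C)(C(C)C)C(C)C)C=C(CCc2ccc(O[Si](C(C)C)(C(C)C)C(C)C)cc2)C1CC=C(C)C | intermediate
22 | 2-(1-methoxy-3-methylbut-2-en-1-yl)-6-(3-methylbut-2-en-1-yl)-3-(triisopropylsilyloxy)-5-{2-[4-(triisopropylsilyloxy)phenyl]ethyl}phenol (racemic) | Oc1c(C(OC)C=C(C)C)c(O[Si](C(C)C)(C(C)C)C(C)C)cc(CCc2ccc(O[Si](C(C)C)(C(C)C)C(C)C)cc2)c1CC=C(C)C | intermediate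
23 | (6Z)-6-(3-methylbut-2-en-1-ylidene)-2-(3-methylbut-2-en-1-yl)-5-(triisopropylsilyloxy)-3-{2-[4-(triisopropylsilyloxy)phenyl]ethyl}cyclohexa-2,4-dien-1-one (o-quinone methide) | O=C1/C(=C\C=C(C)C)C(O[Si](C(C)C)(C(C)C)C(C)C)=CC(CCc2ccc(O[Si](C(C)C)(C(C)C)C(C)C)cc2)=C1CC=C(C)C | intermediate
24 | 2,2-dimethyl-8-(3-methylbut-2-en-1-yl)-5-(triisopropylsilyloxy)-7-{2-[4-(triisopropylsilyloxy)phenyl]ethyl}-2H-chromene | CC(C)=CCc1c(CCc2ccc(O[Si](C(C)C)(C(C)C)C(C)C)cc2)cc(O[Si](C(C)C)(C(C)C)C(C)C)c2c1OC(C)(C)C=C2 | intermediate
25 | 7-[2-(4-hydroxyphenyl)ethyl]-2,2-dimethyl-8-(3-methylbut-2-en-1-yl)-2H-chromen-5-ol | CC(C)=CCc1c(CCc2ccc(O)cc2)cc(O)c2c1OC(C)(C)C=C2 | target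

**Step count and risks**

Total steps: 9. Longest linear sequence: 5 steps (1 → 2 → 5 → 10 → 24 → 25; the alkyne branch 11 → 13 → 14 → 17 → 24 → 25 is of equal length).

Most likely to fail, first: step 8. The cascade may stall after the benzannulation because thermal loss of methanol from the phenol is too slow. The ketene intermediates may be intercepted by the released methanol or by the phenol (ester formation). The allylic methyl ether of the siloxyalkyne may ionise before cycloaddition. The fallback sets out from 10 and comes back at 25, using only established reactions. Compound 10 is heated with ethoxyacetylene 3 (PhMe, 80 °C, sealed tube), the benzannulation in its established form with an alkoxyacetylene; this should give 3-ethoxy-6-(3-methylbut-2-en-1-yl)-5-{2-[4-(triisopropylsilyloxy)phenyl]ethyl}phenol F1, in which the position between the two oxygens is unsubstituted. The free hydroxyl of F1 is alkylated with 3-chloro-3-methylbut-1-yne (DBU, CuCl2 cat., MeCN, 0 °C) to the 1,1-dimethylpropargyl ether F2. Heating F2 (xylene, 140 °C) should bring about the aryl propargyl ether Claisen rearrangement to the only open ortho carbon, [1,5]-hydrogen shift and oxa-6π closure to the 5-ethoxychromene silyl ether F3; the pyran ring is closed at the same O–C bond, and the other oxygen is capped as its ethyl ether. TBAF/AcOH in THF then gives the phenol F4, and NaSEt in DMF at 130 °C cleaves the aryl ethyl ether to give 25.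

Second: step 7. Oxygen transfer from the peroxide to the acetylide may be incomplete, the β-methoxy ynolate may lose methoxide before it is silylated, or silylation may occur on carbon. The fallback sets out from 11 and 3 and comes back at 25, and makes an ynol ether with the same arm without any ynolate. Ethoxyacetylene 3 is deprotonated with n-BuLi (THF, −78 °C) and added to 3-methylbut-2-enal 11 to give 1-ethoxy-5-methylhex-4-en-1-yn-3-ol F5. NaH/MeI in THF gives 1-ethoxy-3-methoxy-5-methylhex-4-en-1-yne F6. F6 takes the place of 17 in step 8 (PhMe, 4 Å MS, 80 °C then 120 °C) and should give the 5-ethoxychromene silyl ether F3, which is carried through F4 to 25 as described for the first fallback.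

Third: step 2. Dimerisation or oligomerisation of the unhindered aldoketene may outrun its cycloaddition to the ynol ether. The fallback sets out from 1 and comes back at 5, using a more electrophilic, slower-dimerising chloroketene. The dianion of 1 (LiN(i-Pr)2, 2 equiv, THF, −78 °C) is chlorinated with CCl4 to 2-chloro-5-methylhex-4-enoic acid F7. (COCl)2/DMF (cat.) gives the acid chloride F8. Et3N in Et2O in the presence of excess 3 generates chloro(3-methylbut-2-en-1-yl)ketene F9, whose [2+2] cycloaddition should give 4-chloro-3-ethoxy-4-(3-methylbut-2-en-1-yl)cyclobut-2-en-1-one F10. Reductive dechlorination (Zn, AcOH, TMEDA, EtOH, 0 °C), as used for dichloroketene-derived cyclobutenones, then gives 5.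

**Further compounds**

F1 | step 8 | 3-ethoxy-6-(3-methylbut-2-en-1-yl)-5-{2-[4-(triisopropylsilyloxy)phenyl]ethyl}phenol | CCOc1cc(CCc2ccc(O[Si](C(C)C)(C(C)C)C(C)C)cc2)c(CC=C(C)C)c(O)c1
F2 | step 8 | {4-[2-(5-ethoxy-3-[(2-methylbut-3-yn-2-yl)oxy]-2-(3-methylbut-2-en-1-yl)phenyl)ethyl]phenoxy}triisopropylsilane | CCOc1cc(CCc2ccc(O[Si](C(C)C)(C(C)C)C(C)C)cc2)c(CC=C(C)C)c(OC(C)(C)C#C)c1
F3 | step 8 | 5-ethoxy-2,2-dimethyl-8-(3-methylbut-2-en-1-yl)-7-{2-[4-(triisopropylsilyloxy)phenyl]ethyl}-2H-chromene | CCOc1cc(CCc2ccc(O[Si](C(C)C)(C(C)C)C(C)C)cc2)c(CC=C(C)C)c2OC(C)(C)C=Cc12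
F4 | step 8 | 4-{2-[5-ethoxy-2,2-dimethyl-8-(3-methylbut-2-en-1-yl)-2H-chromen-7-yl]ethyl}phenol | CCOc1cc(CCc2ccc(O)cc2)c(CC=C(C)C)c2OC(C)(C)C=Cc12
F5 | step 7 | 1-ethoxy-5-methylhex-4-en-1-yn-3-ol (racemic) | CCOC#CC(O)C=C(C)C
F6 | step 7 | 1-ethoxy-3-methoxy-5-methylhex-4-en-1-yne (racemic) | CCOC#CC(OC)C=C(C)C
F7 | step 2 | 2-chloro-5-methylhex-4-enoic acid (racemic) | CC(C)=CCC(Cl)C(=O)O
F8 | step 2 | 2-chloro-5-methylhex-4-enoyl chloride (racemic) | CC(C)=CCC(Cl)C(=O)Cl
F9 | step 2 | chloro(3-methylbut-2-en-1-yl)ketene | CC(C)=CCC(Cl)=C=O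
F10 | step 2 | 4-chloro-3-ethoxy-4-(3-methylbut-2-en-1-yl)cyclobut-2-en-1-one (racemic) | CCOC1=CC(=O)C1(Cl)CC=C(C)C
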